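**Retrosynthetic overview**
- The target is reached by global deprotection (silyl ethers, then benzyl ethers) of a protected erythro triol; the erythro C7 configuration comes from Mitsunobu inversion of the threo (7R,8R) benzylic alcohol.
- The threo alcohol comes from hydride removal of the auxiliary (and reduction of the side-chain ester) in an Evans syn-aldol adduct.
- Key C7–C8 bond: boron-mediated aldol between an N-(aryloxyacetyl)oxazolidinone enolate (sets C8) and 3,4-bis(benzyloxy)benzaldehyde.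
- The imide comes from an aryloxyacetic acid, made by O-alkylation of methyl dihydroferulate with benzyl bromoacetate.
- No ring is constructed: both benzene rings are bought, and the oxazolidinone is a purchased, recoverable auxiliary.

Assumption: lignan numbering is used in the comments (C7 = benzylic carbinol carbon, C8 = aryloxy-bearing carbon, C9 = CH2OH), so the target is (7S,8R), the erythro isomer, named (1S,2R) as a propane-1,3-diol; 3-(4-hydroxy-3-methoxyphenyl)propanoic acid is taken as a catalogue compound.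

**Step 1**
Reactants: 1 3-(4-hydroxy-3-methoxyphenyl)propanoic acid
Product: 2 methyl 3-(4-hydroxy-3-methoxyphenyl)propanoate
Conditions: MeOH, H2SO4 (cat.), reflux
Reagents that add atoms: methanol, CO
Why: Fischer esterification converts only the carboxylic acid and leaves the phenol free for the next step.

**Step 2**
Reactants: 2 methyl 3-(4-hydroxy-3-methoxyphenyl)propanoate; 3 benzyl bromoacetate
Product: 4 methyl 3-{4-[2-(benzyloxy)-2-oxoethoxy]-3-methoxyphenyl}propanoate
Conditions: K2CO3, acetone, reflux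
Reagents that add atoms: none
Why: Williamson ether synthesis, the phenoxide displacing the activated α-bromide, while both esters tolerate carbonate in acetone.

**Step 3**
Reactants: 4 methyl 3-{4-[2-(benzyloxy)-2-oxoethoxy]-3-methoxyphenyl}propanoate
Product: 5 2-[2-methoxy-4-(3-methoxy-3-oxopropyl)phenoxy]acetic acid
Conditions: H2 (1 atm), 10% Pd/C, EtOAc, rt
Reagents that add atoms: none
Why: Catalytic hydrogenolysis cleaves the benzyl ester selectively and leaves the methyl ester and the aryl ether intact.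

**Step 4**
Reactants: 5 2-[2-methoxy-4-(3-methoxy-3-oxopropyl)phenoxy]acetic acid; 6 (4S)-4-benzyl-1,3-oxazolidin-2-one
Product: 8 methyl 3-(4-{2-[(4S)-4-benzyl-2-oxo-1,3-oxazolidin-3-yl]-2-oxoethoxy}-3-methoxyphenyl)propanoate, via mixed pivalic anhydride 7 (not isolated)
Conditions: PivCl, Et3N, THF, −20 → 0 °C; then 6, LiCl, rt
Reagents that add atoms: none
Why: N-acylation through the mixed pivalic anhydride, in which the LiCl/Et3N-activated oxazolidinone attacks the unhindered aryloxyacetyl carbonyl and the remote methyl ester is not touched.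

**Step 5**
Reactants: 8 methyl 3-(4-{2-[(4S)-4-benzyl-2-oxo-1,3-oxazolidin-3-yl]-2-oxoethoxy}-3-methoxyphenyl)propanoate; 9 3,4-bis(benzyloxy)benzaldehyde
Product: 12 methyl 3-[4-({(2S,3R)-1-[(4S)-4-benzyl-2-oxo-1,3-oxazolidin-3-yl]-3-[3,4-bis(benzyloxy)phenyl]-3-hydroxy-1-oxopropan-2-yl}oxy)-3-methoxyphenyl]propanoate, via boron Z-enolate 10 (not isolated), via boron aldolate 11 (not isolated)
Conditions: Bu2BOTf, i-Pr2NEt, CH2Cl2, −78 → 0 °C; then 9, −78 → 0 °C; then pH 7 buffer, MeOH, 30% H2O2, 0 °C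
Reagents that add atoms: none
Why: Evans boron aldol, in which the Z-dibutylboron enolate reacts through a dipole-minimised Zimmerman–Traxler chair on the enolate face remote from the benzyl group, giving the syn adduct with C8 in its final configuration (2S in the imide) and C7 as R (3R).

**Step 6**
Reactants: 12 methyl 3-[4-({(2S,3R)-1-[(4S)-4-benzyl-2-oxo-1,3-oxazolidin-3-yl]-3-[3,4-bis(benzyloxy)phenyl]-3-hydroxy-1-oxopropan-2-yl}oxy)-3-methoxyphenyl]propanoate
Product: 13 (1R,2R)-1-[3,4-bis(benzyloxy)phenyl]-2-[4-(3-hydroxypropyl)-2-methoxyphenoxy]propane-1,3-diol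
Conditions: LiBH4 (4 equiv), THF, MeOH (2 equiv), 0 °C → rt
Reagents that add atoms: none
Why: Hydride reduction of the activated exocyclic imide carbonyl releases the auxiliary and gives the C9 alcohol, and the same reagent reduces the methyl ester to the 3-hydroxypropyl chain without touching either stereocentre.

**Step 7**
Reactants: 13 (1R,2R)-1-[3,4-bis(benzyloxy)phenyl]-2-[4-(3-hydroxypropyl)-2-methoxyphenoxy]propane-1,3-diol
Product: 14 (1R,2R)-1-[3,4-bis(benzyloxy)phenyl]-3-{[tert-butyl(dimethyl)silyl]oxy}-2-[4-(3-{[tert-butyl(dimethyl)silyl]oxy}propyl)-2-methoxyphenoxy]propan-1-ol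
Conditions: TBSCl (2.2 equiv), imidazole, CH2Cl2, 0 °C
Reagents that add atoms: tert-butyldimethylsilyl chloride, CC(C)(C)[Si](C)(C)Cl
Why: Selective silyl ether formation, because the two primary hydroxyls react far faster with TBSCl than the hindered secondary benzylic one.

**Step 8**
Reactants: 14 (1R,2R)-1-[3,4-bis(benzyloxy)phenyl]-3-{[tert-butyl(dimethyl)silyl]oxy}-2-[4-(3-{[tert-butyl(dimethyl)silyl]oxy}propyl)-2-methoxyphenoxy]propan-1-ol
Product: 15 (1S,2R)-1-[3,4-bis(benzyloxy)phenyl]-3-{[tert-butyl(dimethyl)silyl]oxy}-2-[4-(3-{[tert-butyl(dimethyl)silyl]oxy}propyl)-2-methoxyphenoxy]propyl 4-nitrobenzoate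
Conditions: 4-nitrobenzoic acid, PPh3, DIAD, toluene, 0 °C → rt
Reagents that add atoms: 4-nitrobenzoic acid, O=C(O)c1ccc(cc1)[N+](=O)[O-]
Why: Mitsunobu reaction, the carboxylate displacing the oxyphosphonium group by SN2 with inversion so that C7 becomes S (erythro), with the adjacent aryloxy group and the non-polar solvent disfavouring benzylic ionisation.

**Step 9**
Reactants: 15 (1S,2R)-1-[3,4-bis(benzyloxy)phenyl]-3-{[tert-butyl(dimethyl)silyl]oxy}-2-[4-(3-{[tert-butyl(dimethyl)silyl]oxy}propyl)-2-methoxyphenoxy]propyl 4-nitrobenzoate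
Product: 16 (1S,2R)-1-[3,4-bis(benzyloxy)phenyl]-3-{[tert-butyl(dimethyl)silyl]oxy}-2-[4-(3-{[tert-butyl(dimethyl)silyl]oxy}propyl)-2-methoxyphenoxy]propan-1-ol
Conditions: K2CO3 (cat.), MeOH/THF, 0 °C → rt
Reagents that add atoms: none
Why: Base-catalysed transesterification (methanolysis) of the activated 4-nitrobenzoate proceeds by acyl–oxygen cleavage, so the new C7 configuration is retained and the silyl and benzyl ethers survive.

**Step 10**
Reactants: 16 (1S,2R)-1-[3,4-bis(benzyloxy)phenyl]-3-{[tert-butyl(dimethyl)silyl]oxy}-2-[4-(3-{[tert-butyl(dimethyl)silyl]oxy}propyl)-2-methoxyphenoxy]propan-1-ol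
Product: 17 (1S,2R)-1-[3,4-bis(benzyloxy)phenyl]-2-[4-(3-hydroxypropyl)-2-methoxyphenoxy]propane-1,3-diol
Conditions: TBAF (2.5 equiv), THF, 0 °C → rt
Reagents that add atoms: none
Why: Fluoride-mediated desilylation removes both TBS ethers under non-acidic conditions that cannot ionise the electron-rich benzylic alcohol.

**Step 11**
Reactants: 17 (1S,2R)-1-[3,4-bis(benzyloxy)phenyl]-2-[4-(3-hydroxypropyl)-2-methoxyphenoxy]propane-1,3-diol
Product: 18 (1S,2R)-1-(3,4-dihydroxyphenyl)-2-[4-(3-hydroxypropyl)-2-methoxyphenoxy]propane-1,3-diol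
Conditions: H2 (1 atm), 10% Pd/C, EtOAc/MeOH, rt, stopped at complete debenzylation
Reagents that add atoms: none
Why: Catalytic hydrogenolysis of the two aryl benzyl ethers is fast under neutral conditions, under which the secondary benzylic alcohol and the C8 aryl ether are retained, and it reveals the air-sensitive catechol last.

**Compound list**
1 | 3-(4-hydroxy-3-methoxyphenyl)propanoic acid | COc1cc(CCC(=O)O)ccc1O | starting material
2 | methyl 3-(4-hydroxy-3-methoxyphenyl)propanoate | COc1cc(CCC(=O)OC)ccc1O | intermediate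
3 | benzyl bromoacetate | BrCC(=O)OCc1ccccc1 | starting material
4 | methyl 3-{4-[2-(benzyloxy)-2-oxoethoxy]-3-methoxyphenyl}propanoate | COc1cc(CCC(=O)OC)ccc1OCC(=O)OCc1ccccc1 | intermediate
5 | 2-[2-methoxy-4-(3-methoxy-3-oxopropyl)phenoxy]acetic acid | COc1cc(CCC(=O)OC)ccc1OCC(=O)O | intermediate
6 | (4S)-4-benzyl-1,3-oxazolidin-2-one | O=C1N[C@@H](Cc2ccccc2)CO1 | starting material
7 | 2-[2-methoxy-4-(3-methoxy-3-oxopropyl)phenoxy]acetic 2,2-dimethylpropanoic anhydride (mixed pivalic anhydride) | COc1cc(CCC(=O)OC)ccc1OCC(=O)OC(=O)C(C)(C)C | intermediate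
8 | methyl 3-(4-{2-[(4S)-4-benzyl-2-oxo-1,3-oxazolidin-3-yl]-2-oxoethoxy}-3-methoxyphenyl)propanoate | COc1cc(CCC(=O)OC)ccc1OCC(=O)N1[C@@H](Cc2ccccc2)COC1=O | intermediate
9 | 3,4-bis(benzyloxy)benzaldehyde | O=Cc1ccc(OCc2ccccc2)c(OCc2ccccc2)c1 | starting material
10 | (Z)-dibutylboron enolate of imide 8 | CCCCB(CCCC)O/C(=C\Oc1ccc(CCC(=O)OC)cc1OC)N1[C@@H](Cc2ccccc2)COC1=O | intermediate
11 | O3-dibutylboron aldolate of adduct 12 | COc1cc(CCC(=O)OC)ccc1O[C@H](C(=O)N1[C@@H](Cc2ccccc2)COC1=O)[C@H](OB(CCCC)CCCC)c1ccc(OCc2ccccc2)c(OCc2ccccc2)c1 | intermediate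
12 | methyl 3-[4-({(2S,3R)-1-[(4S)-4-benzyl-2-oxo-1,3-oxazolidin-3-yl]-3-[3,4-bis(benzyloxy)phenyl]-3-hydroxy-1-oxopropan-2-yl}oxy)-3-methoxyphenyl]propanoate | COc1cc(CCC(=O)OC)ccc1O[C@H](C(=O)N1[C@@H](Cc2ccccc2)COC1=O)[C@H](O)c1ccc(OCc2ccccc2)c(OCc2ccccc2)c1 | intermediate
13 | (1R,2R)-1-[3,4-bis(benzyloxy)phenyl]-2-[4-(3-hydroxypropyl)-2-methoxyphenoxy]propane-1,3-diol | COc1cc(CCCO)ccc1O[C@H](CO)[C@H](O)c1ccc(OCc2ccccc2)c(OCc2ccccc2)c1 | intermediate
14 | (1R,2R)-1-[3,4-bis(benzyloxy)phenyl]-3-{[tert-butyl(dimethyl)silyl]oxy}-2-[4-(3-{[tert-butyl(dimethyl)silyl]oxy}propyl)-2-methoxyphenoxy]propan-1-ol | COc1cc(CCCO[Si](C)(C)C(C)(C)C)ccc1O[C@H](CO[Si](C)(C)C(C)(C)C)[C@H](O)c1ccc(OCc2ccccc2)c(OCc2ccccc2)c1 | intermediate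
15 | (1S,2R)-1-[3,4-bis(benzyloxy)phenyl]-3-{[tert-butyl(dimethyl)silyl]oxy}-2-[4-(3-{[tert-butyl(dimethyl)silyl]oxy}propyl)-2-methoxyphenoxy]propyl 4-nitrobenzoate | COc1cc(CCCO[Si](C)(C)C(C)(C)C)ccc1O[C@H](CO[Si](C)(C)C(C)(C)C)[C@@H](OC(=O)c1ccc(cc1)[N+](=O)[O-])c1ccc(OCc2ccccc2)c(OCc2ccccc2)c1 | intermediate
16 | (1S,2R)-1-[3,4-bis(benzyloxy)phenyl]-3-{[tert-butyl(dimethyl)silyl]oxy}-2-[4-(3-{[tert-butyl(dimethyl)silyl]oxy}propyl)-2-methoxyphenoxy]propan-1-ol | COc1cc(CCCO[Si](C)(C)C(C)(C)C)ccc1O[C@H](CO[Si](C)(C)C(C)(C)C)[C@@H](O)c1ccc(OCc2ccccc2)c(OCc2ccccc2)c1 | intermediate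
17 | (1S,2R)-1-[3,4-bis(benzyloxy)phenyl]-2-[4-(3-hydroxypropyl)-2-methoxyphenoxy]propane-1,3-diol | COc1cc(CCCO)ccc1O[C@H](CO)[C@@H](O)c1ccc(OCc2ccccc2)c(OCc2ccccc2)c1 | intermediate
18 | (1S,2R)-1-(3,4-dihydroxyphenyl)-2-[4-(3-hydroxypropyl)-2-methoxyphenoxy]propane-1,3-diol | COc1cc(CCCO)ccc1O[C@H](CO)[C@@H](O)c1ccc(O)c(O)c1 | target

**Totals**
Total step count: 11. Longest linear sequence: 11 steps (1 → 18); compounds 3, 6 and 9 are bought.

**Steps most likely to fail**

Step 8 (Mitsunobu inversion). The carbinol is hindered and electron-rich, so partial ionisation (loss of clean inversion) or elimination is possible. The fallback sets out from 14 and comes back at 16, bypassing steps 8 and 9. Alcohol 14 is oxidised with Dess–Martin periodinane in NaHCO3-buffered CH2Cl2 at 0 °C to (2R)-1-[3,4-bis(benzyloxy)phenyl]-3-{[tert-butyl(dimethyl)silyl]oxy}-2-[4-(3-{[tert-butyl(dimethyl)silyl]oxy}propyl)-2-methoxyphenoxy]propan-1-one F1, which is used without delay to avoid epimerisation at C8. The ketone is then reduced under chelation control (Zn(BH4)2, Et2O, −30 °C): zinc bridging the carbonyl and the α-(2-methoxyphenoxy) oxygens should direct hydride past H-8 to the anti (erythro) alcohol 16. This selectivity is expected from the chelation model rather than proven for this substrate; any threo alcohol formed is 14 itself and is recycled.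

Step 5 (boron aldol). The poly-oxygenated imide may enolise incompletely or give an eroded diastereomer ratio. The fallback sets out from 5 and comes back at 13. Acid 5 is coupled with (4S)-4-benzyl-1,3-thiazolidine-2-thione (EDC·HCl, DMAP, CH2Cl2) to give methyl 3-(4-{2-[(4S)-4-benzyl-2-thioxo-1,3-thiazolidin-3-yl]-2-oxoethoxy}-3-methoxyphenyl)propanoate F2. Its chlorotitanium enolate (TiCl4, i-Pr2NEt, N-methylpyrrolidinone, CH2Cl2, −78 → 0 °C, Crimmins-type non-chelated chair) adds to aldehyde 9 to give the same syn topology in methyl 3-[4-({(2S,3R)-1-[(4S)-4-benzyl-2-thioxo-1,3-thiazolidin-3-yl]-3-[3,4-bis(benzyloxy)phenyl]-3-hydroxy-1-oxopropan-2-yl}oxy)-3-methoxyphenyl]propanoate F3. The yellow thioimide is then reduced with LiBH4 exactly as in step 6 to give 13.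

Step 6 (double reduction with LiBH4). The ester may reduce slowly, and retro-aldol or endocyclic cleavage can compete. The fallback sets out from 12 and comes back at 13. The auxiliary and the methyl ester are both cleaved hydrolytically (LiOH, H2O2, THF/H2O, 0 °C → rt, then Na2SO3) to give (2S,3R)-3-[3,4-bis(benzyloxy)phenyl]-2-[4-(2-carboxyethyl)-2-methoxyphenoxy]-3-hydroxypropanoic acid F4. Both carboxylic acids are then reduced with BH3·THF (0 °C → rt), which leaves the benzyl ethers and the stereocentres alone, to give 13.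

**Further compounds**
F1 | step 8 | (2R)-1-[3,4-bis(benzyloxy)phenyl]-3-{[tert-butyl(dimethyl)silyl]oxy}-2-[4-(3-{[tert-butyl(dimethyl)silyl]oxy}propyl)-2-methoxyphenoxy]propan-1-one | COc1cc(CCCO[Si](C)(C)C(C)(C)C)ccc1O[C@H](CO[Si](C)(C)C(C)(C)C)C(=O)c1ccc(OCc2ccccc2)c(OCc2ccccc2)c1
F2 | step 5 | methyl 3-(4-{2-[(4S)-4-benzyl-2-thioxo-1,3-thiazolidin-3-yl]-2-oxoethoxy}-3-methoxyphenyl)propanoate | COc1cc(CCC(=O)OC)ccc1OCC(=O)N1[C@@H](Cc2ccccc2)CSC1=S
F3 | step 5 | methyl 3-[4-({(2S,3R)-1-[(4S)-4-benzyl-2-thioxo-1,3-thiazolidin-3-yl]-3-[3,4-bis(benzyloxy)phenyl]-3-hydroxy-1-oxopropan-2-yl}oxy)-3-methoxyphenyl]propanoate | COc1cc(CCC(=O)OC)ccc1O[C@H](C(=O)N1[C@@H](Cc2ccccc2)CSC1=S)[C@H](O)c1ccc(OCc2ccccc2)c(OCc2ccccc2)c1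
F4 | step 6 | (2S,3R)-3-[3,4-bis(benzyloxy)phenyl]-2-[4-(2-carboxyethyl)-2-methoxyphenoxy]-3-hydroxypropanoic acid | COc1cc(CCC(=O)O)ccc1O[C@H](C(=O)O)[C@H](O)c1ccc(OCc2ccccc2)c(OCc2ccccc2)c1
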